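**Plan**

Retrosynthesis: the ester C–O bond at C1' and the two O–methyl bonds on ring B are cut first, then quinone ring A is cut at C1–C2 and C3–C4.
Enabling feature: in ring A (C1, C2, C3, C4, C4a, C8a) the C2–C3 unit, with the side chain on C2 and hydrogen on C3, is a terminal propargylic alkyne; C1, C4, C4a and C8a with the oxygens on C5 and C8 are a symmetric 3,6-dioxygenated phthaloyl unit, i.e. a benzocyclobutene-1,2-dione opened by cobalt.
Rings, forward: ring B is bought as 2-bromo-1,4-dimethoxybenzene; a four-membered ring is fused on by aryne [2+2] cycloaddition and oxidised to the 1,2-dione; monovalent cobalt opens it to a five-membered metallacycle; ring A closes last by alkyne insertion.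
Chain: the C8 enyne comes from 4-methylpent-3-enoic acid and ethynyltrimethylsilane through a silyl ynone; after the annulation the silyl ether is exchanged for the 3-methylbut-2-enoate and ring B is demethylated oxidatively.
Stereochemistry: the single stereocentre C1' (S) is set by asymmetric transfer hydrogenation of the ynone with the (S,S)-diamine ruthenium catalyst and is carried unchanged to the target.

Key step: step 11

Remark: naphthazarins equilibrate rapidly between tautomers, so the 2-substituted 5,8-dihydroxy-1,4-naphthoquinone drawn for the target and its 6-substituted tautomer are one compound; ClCo(PPh3)3 is taken as a purchasable reagent.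

**Route**

Step 1
Reactants: 1 2-bromo-1,4-dimethoxybenzene; 2 1,1-dimethoxyethene
Product: 4 2,5,7,7-tetramethoxybicyclo[4.2.0]octa-1,3,5-triene (3,6-dimethoxybenzocyclobutenone dimethyl ketal), via 3,6-dimethoxybenzyne 3 (not isolated)
Conditions: NaNH2, THF, reflux
Reagents that add atoms: none
Why: NaNH2 eliminates HBr from 1 to give the symmetric aryne 3, which the electron-rich ketene acetal 2 traps in a stepwise polar aryne [2+2] cycloaddition, and the symmetry of 3 allows only one regioisomer.

Step 2
Reactants: 4 2,5,7,7-tetramethoxybicyclo[4.2.0]octa-1,3,5-triene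
Product: 5 2,5-dimethoxybicyclo[4.2.0]octa-1,3,5-trien-7-one (3,6-dimethoxybenzocyclobutenone)
Conditions: 1 M aq. HCl, THF, rt
Reagents that add atoms: water, O
Why: Mild aqueous acid hydrolyses the dimethyl ketal through the oxocarbenium ion without opening the strained four-membered ring, a standard ketal hydrolysis.

Step 3
Reactants: 5 2,5-dimethoxybicyclo[4.2.0]octa-1,3,5-trien-7-one
Product: 6 8,8-dibromo-2,5-dimethoxybicyclo[4.2.0]octa-1,3,5-trien-7-one
Conditions: NBS (2.2 equiv), (PhCO2)2 (cat.), CCl4 (or PhCF3), reflux, hν
Reagents that add atoms: N-bromosuccinimide, O=C1CCC(=O)N1Br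
Why: The CH2 group of 5 is both benzylic and alpha to the carbonyl, so Wohl–Ziegler radical bromination should occur there twice, while the non-polar medium and radical initiation disfavour electrophilic bromination of the dimethoxyarene ring.

Step 4
Reactants: 6 8,8-dibromo-2,5-dimethoxybicyclo[4.2.0]octa-1,3,5-trien-7-one
Product: 7 2,5-dimethoxybicyclo[4.2.0]octa-1,3,5-triene-7,8-dione (3,6-dimethoxybenzocyclobutene-1,2-dione)
Conditions: 50% aq. H2SO4, 50–60 °C
Reagents that add atoms: water, O
Why: Hydrolysis of the benzylic geminal dibromide, assisted by the electron-rich arene, unmasks the second carbonyl to give the 1,2-dione, and the aryl methyl ethers tolerate aqueous sulfuric acid of this strength.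

Step 5
Reactants: 7 2,5-dimethoxybicyclo[4.2.0]octa-1,3,5-triene-7,8-dione
Product: 9 chloro(dimethylglyoxime)(pyridine)(3,6-dimethoxyphthaloyl)cobalt (six-coordinate trivalent cobalt metallacycle), via chlorobis(triphenylphosphine)(3,6-dimethoxyphthaloyl)cobalt 8 (not isolated)
Conditions: ClCo(PPh3)3, PhCl, rt; then dimethylglyoxime, pyridine, rt
Reagents that add atoms: chlorotris(triphenylphosphine)cobalt, Cl[Co-3]([P+](c1ccccc1)(c1ccccc1)c1ccccc1)([P+](c1ccccc1)(c1ccccc1)c1ccccc1)[P+](c1ccccc1)(c1ccccc1)c1ccccc1; dimethylglyoxime, CC(=NO)C(C)=NO; pyridine, c1ccncc1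
Why: Monovalent cobalt adds oxidatively into the strained C7–C8 bond between the two carbonyl carbons of 7 to give the five-membered phthaloyl metallacycle of trivalent cobalt 8, and exchange of both phosphines for dimethylglyoxime and pyridine gives the air-stable complex 9, the known activated form for alkyne insertion.

Step 6
Reactants: 10 4-methylpent-3-enoic acid
Product: 12 N-methoxy-N,4-dimethylpent-3-enamide, via acyl imidazole 11 (not isolated)
Conditions: CDI, CH2Cl2, 0 °C to rt; then MeNHOMe·HCl, rt
Reagents that add atoms: N,O-dimethylhydroxylamine hydrochloride, CNOC.Cl; 1,1'-carbonyldiimidazole, O=C(n1ccnc1)n1ccnc1 (atoms retained only in 11)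
Why: Carbonyldiimidazole converts the acid into acyl imidazole 11 under near-neutral conditions that should leave the skipped alkene in place, and N,O-dimethylhydroxylamine then gives the Weinreb amide.

Step 7
Reactants: 12 N-methoxy-N,4-dimethylpent-3-enamide; 13 ethynyltrimethylsilane
Product: 16 6-methyl-1-(trimethylsilyl)hept-5-en-1-yn-3-one, via lithium (trimethylsilyl)acetylide 14 (not isolated), via lithium hemiaminal adduct 15 (not isolated)
Conditions: 13, n-BuLi, THF, −78 °C; then 12, −78 to −20 °C; AcOH quench at −78 °C
Reagents that add atoms: n-butyllithium, [Li]CCCC (lithium retained only in 14 and 15)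
Why: In this Weinreb ketone synthesis the lithium acetylide adds once to give the chelated tetrahedral adduct 15, which collapses to the ynone only on the cold acidic quench, so neither over-addition nor base-induced migration of the alkene into conjugation should occur.

Step 8
Reactants: 16 6-methyl-1-(trimethylsilyl)hept-5-en-1-yn-3-one
Product: 17 (S)-6-methyl-1-(trimethylsilyl)hept-5-en-1-yn-3-ol
Conditions: Ru[(S,S)-TsNCHPhCHPhNH](η6-p-cymene) (1 mol %), i-PrOH, rt
Reagents that add atoms: none
Why: In this Noyori asymmetric transfer hydrogenation of an alkynyl ketone the divalent ruthenium hydride/amine complex of the (S,S)-diamine delivers hydride to the carbonyl face that places the alkyne where an aryl group normally sits, which sets the (S)-carbinol centre, and the base-free medium protects the skipped enone from isomerisation.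

Step 9
Reactants: 17 (S)-6-methyl-1-(trimethylsilyl)hept-5-en-1-yn-3-ol
Product: 18 (S)-tert-butyldimethyl{[6-methyl-1-(trimethylsilyl)hept-5-en-1-yn-3-yl]oxy}silane
Conditions: TBSCl, imidazole, DMF, rt
Reagents that add atoms: tert-butyldimethylsilyl chloride, CC(C)(C)[Si](C)(C)Cl
Why: This is a standard imidazole-promoted silylation of a secondary alcohol in which no bond to the stereocentre is broken.

Step 10
Reactants: 18 (S)-tert-butyldimethyl{[6-methyl-1-(trimethylsilyl)hept-5-en-1-yn-3-yl]oxy}silane
Product: 19 (S)-tert-butyldimethyl[(6-methylhept-5-en-1-yn-3-yl)oxy]silane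
Conditions: K2CO3 (0.2 equiv), MeOH, rt
Reagents that add atoms: none
Why: Methoxide from K2CO3 in methanol cleaves the C(sp)–Si bond selectively (protodesilylation), the hindered secondary silyl ether being stable under these conditions.

Step 11
Reactants: 9 chloro(dimethylglyoxime)(pyridine)(3,6-dimethoxyphthaloyl)cobalt; 19 (S)-tert-butyldimethyl[(6-methylhept-5-en-1-yn-3-yl)oxy]silane
Product: 20 (S)-2-[1-(tert-butyldimethylsilyloxy)-4-methylpent-3-enyl]-5,8-dimethoxy-1,4-naphthoquinone
Conditions: CoCl2·6H2O (cat.), MeCN, 80 °C, N2
Reagents that add atoms: none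
Why: The Lewis acid CoCl2·6H2O labilises a ligand on the saturated trivalent cobalt centre of 9, the terminal alkyne of 19 binds in the freed site and inserts into one cobalt–acyl bond (first C–C bond, C1–C2 or its equivalent C4–C3) to give a seven-membered cobaltacycle, and C–C reductive elimination forms the second bond and releases the quinone together with monovalent cobalt. The closest known reaction type is the naphthoquinone synthesis from phthaloylcobalt complexes of benzocyclobutenediones and alkynes, a metal-mediated formal [4+2] annulation. Ring A is closed as a six-membered carbocycle by reductive elimination from the seven-membered metallacycle and appears directly at the quinone oxidation level, so no later oxidation is needed. No stereocentre is created; the (S)-centre at C1' enters ready-made and none of its bonds is touched. The step needs chemoselective insertion of the alkyne in the presence of the trisubstituted alkene, which the far stronger binding and faster insertion of a terminal alkyne at cobalt should secure, and it needs no regiocontrol because the two acyl carbons of the 3,6-dimethoxyphthaloyl unit are equivalent, so only the 2-substituted quinone with C3–H can form. The bulky silyl ether keeps the propargylic oxygen away from cobalt, and any of it lost to the hydrated Lewis acid would simply appear as 21, the product of the next step.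

Step 12
Reactants: 20 (S)-2-[1-(tert-butyldimethylsilyloxy)-4-methylpent-3-enyl]-5,8-dimethoxy-1,4-naphthoquinone
Product: 21 (S)-2-(1-hydroxy-4-methylpent-3-enyl)-5,8-dimethoxy-1,4-naphthoquinone
Conditions: HF·pyridine, pyridine/THF, 0 °C to rt
Reagents that add atoms: none
Why: Buffered HF·pyridine cleaves the O–Si bond through formation of the strong Si–F bond under non-basic conditions, which avoids the base sensitivity of the quinone and leaves the stereocentre untouched.

Step 13
Reactants: 21 (S)-2-(1-hydroxy-4-methylpent-3-enyl)-5,8-dimethoxy-1,4-naphthoquinone; 22 3-methylbut-2-enoic acid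
Product: 23 (S)-1-(5,8-dimethoxy-1,4-dioxo-1,4-dihydronaphthalen-2-yl)-4-methylpent-3-enyl 3-methylbut-2-enoate
Conditions: DCC, DMAP (cat.), CH2Cl2, 0 °C to rt
Reagents that add atoms: none
Why: In this Steglich esterification DMAP transfers the acyl group from the O-acylisourea to the secondary alcohol with retention at C1', and the carbodiimide route avoids the vinylketene pathway that deconjugates this acid when its chloride is used with amine bases.

Step 14
Reactants: 23 (S)-1-(5,8-dimethoxy-1,4-dioxo-1,4-dihydronaphthalen-2-yl)-4-methylpent-3-enyl 3-methylbut-2-enoate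
Product: 25 alkannin β,β-dimethylacrylate [(S)-1-(5,8-dihydroxy-1,4-dioxo-1,4-dihydronaphthalen-2-yl)-4-methylpent-3-enyl 3-methylbut-2-enoate], via naphthalene-1,4,5,8-tetraone ester 24 (not isolated)
Conditions: AgO, 6 M HNO3, acetone, rt, a few minutes; then aq. Na2S2O4, EtOAc, brief, air
Reagents that add atoms: water, O (the two oxygens on ring B; water is regenerated from AgO and acid in the overall equation)
Why: Divalent silver oxidises the p-dimethoxyarene ring B by two electrons with loss of both methyl groups as methanol to give tetraone 24, and mild two-electron reduction with dithionite then gives the naphthazarin, an oxidative demethylation established for 5,8-dimethoxy-1,4-naphthoquinones that carry acyloxyalkyl side chains.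

**Compound list**

1 | 2-bromo-1,4-dimethoxybenzene | COc1ccc(OC)c(Br)c1 | starting material
2 | 1,1-dimethoxyethene | C=C(OC)OC | starting material
3 | 3,6-dimethoxybenzyne (not isolated) | COC1=CC=C(OC)C#C1 | intermediate
4 | 2,5,7,7-tetramethoxybicyclo[4.2.0]octa-1,3,5-triene | COc1ccc(OC)c2c1CC2(OC)OC | intermediate
5 | 2,5-dimethoxybicyclo[4.2.0]octa-1,3,5-trien-7-one | COc1ccc(OC)c2c1CC2=O | intermediate
6 | 8,8-dibromo-2,5-dimethoxybicyclo[4.2.0]octa-1,3,5-trien-7-one | COc1ccc(OC)c2c1C(Br)(Br)C2=O | intermediate
7 | 2,5-dimethoxybicyclo[4.2.0]octa-1,3,5-triene-7,8-dione (3,6-dimethoxybenzocyclobutene-1,2-dione) | COc1ccc(OC)c2c1C(=O)C2=O | intermediate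
8 | chlorobis(triphenylphosphine)(3,6-dimethoxyphthaloyl)cobalt, five-coordinate trivalent cobalt (not isolated) | COc1ccc(OC)c2c1C(=O)[Co-2](Cl)([P+](c1ccccc1)(c1ccccc1)c1ccccc1)([P+](c1ccccc1)(c1ccccc1)c1ccccc1)C2=O | intermediate
9 | chloro(dimethylglyoxime)(pyridine)(3,6-dimethoxyphthaloyl)cobalt, six-coordinate trivalent cobalt | COc1ccc(OC)c2c1C(=O)[Co-3]3(Cl)([n+]4ccccc4)([N+](O)=C(C)C(C)=[N+]3O)C2=O | intermediate
10 | 4-methylpent-3-enoic acid | CC(C)=CCC(=O)O | starting material
11 | 1-(4-methylpent-3-enoyl)imidazole (not isolated) | CC(C)=CCC(=O)n1ccnc1 | intermediate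
12 | N-methoxy-N,4-dimethylpent-3-enamide | CC(C)=CCC(=O)N(C)OC | intermediate
13 | ethynyltrimethylsilane | C#C[Si](C)(C)C | starting material
14 | lithium (trimethylsilyl)acetylide (not isolated) | [Li]C#C[Si](C)(C)C | intermediate
15 | lithium 3-[methoxy(methyl)amino]-6-methyl-1-(trimethylsilyl)hept-5-en-1-yn-3-olate, racemic (not isolated) | CC(C)=CCC(O[Li])(C#C[Si](C)(C)C)N(C)OC | intermediate
16 | 6-methyl-1-(trimethylsilyl)hept-5-en-1-yn-3-one | CC(C)=CCC(=O)C#C[Si](C)(C)C | intermediate
17 | (S)-6-methyl-1-(trimethylsilyl)hept-5-en-1-yn-3-ol | CC(C)=CC[C@H](O)C#C[Si](C)(C)C | intermediate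
18 | (S)-tert-butyldimethyl{[6-methyl-1-(trimethylsilyl)hept-5-en-1-yn-3-yl]oxy}silane | CC(C)=CC[C@H](O[Si](C)(C)C(C)(C)C)C#C[Si](C)(C)C | intermediate
19 | (S)-tert-butyldimethyl[(6-methylhept-5-en-1-yn-3-yl)oxy]silane | CC(C)=CC[C@H](O[Si](C)(C)C(C)(C)C)C#C | intermediate
20 | (S)-2-[1-(tert-butyldimethylsilyloxy)-4-methylpent-3-enyl]-5,8-dimethoxy-1,4-naphthoquinone | CC(C)=CC[C@H](O[Si](C)(C)C(C)(C)C)C1=CC(=O)c2c(OC)ccc(OC)c2C1=O | intermediate
21 | (S)-2-(1-hydroxy-4-methylpent-3-enyl)-5,8-dimethoxy-1,4-naphthoquinone | CC(C)=CC[C@H](O)C1=CC(=O)c2c(OC)ccc(OC)c2C1=O | intermediate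
22 | 3-methylbut-2-enoic acid | CC(C)=CC(=O)O | starting material
23 | (S)-1-(5,8-dimethoxy-1,4-dioxo-1,4-dihydronaphthalen-2-yl)-4-methylpent-3-enyl 3-methylbut-2-enoate | CC(C)=CC[C@H](OC(=O)C=C(C)C)C1=CC(=O)c2c(OC)ccc(OC)c2C1=O | intermediate
24 | (S)-4-methyl-1-(1,4,5,8-tetraoxo-1,4,5,8-tetrahydronaphthalen-2-yl)pent-3-enyl 3-methylbut-2-enoate (not isolated) | CC(C)=CC[C@H](OC(=O)C=C(C)C)C1=CC(=O)C2=C(C1=O)C(=O)C=CC2=O | intermediate
25 | alkannin β,β-dimethylacrylate, (S)-1-(5,8-dihydroxy-1,4-dioxo-1,4-dihydronaphthalen-2-yl)-4-methylpent-3-enyl 3-methylbut-2-enoate | CC(C)=CC[C@H](OC(=O)C=C(C)C)C1=CC(=O)c2c(O)ccc(O)c2C1=O | target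

**Step count and risks**

Total: 14 steps. Longest linear sequence: 9 steps (steps 1–5 then 11–14, or equally steps 6–10 then 11–14).

Steps most likely to fail:

1. Step 11. The insertion may be slow at the hindered propargylic alkyne. Alkyne oligomerisation at cobalt may compete, and the hydrated Lewis acid may strip the silyl ether at 80 °C. The fallback is metal-free and sets out from dione 7 and alkyne 19. Alkyne 19 would be deprotonated with n-BuLi in THF at −78 °C to lithium (S)-3-(tert-butyldimethylsilyloxy)-6-methylhept-5-en-1-yn-1-ide F1. This would be added to one of the two equivalent carbonyls of 7 and quenched with acetic acid to give 8-[(3S)-3-(tert-butyldimethylsilyloxy)-6-methylhept-5-en-1-yn-1-yl]-8-hydroxy-2,5-dimethoxybicyclo[4.2.0]octa-1,3,5-trien-7-one F2, as a mixture of carbinol epimers that is of no consequence. Heating F2 in p-xylene at about 140 °C should bring about a Moore rearrangement: electrocyclic opening of the four-membered ring to the ketene, six-membered closure onto the alkyne and transfer of the hydroxyl hydrogen to C3. This forms the same two ring A bonds and returns to the route at quinone 20.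

2. Step 14. Nitric acid and divalent silver may attack the trisubstituted alkene or solvolyse the ester before the electron-poor ring B is fully oxidised, and the dithionite work-up may over-reduce the product. The fallback is non-oxidative and sets out from 23. BCl3 in CH2Cl2 at −78 to −20 °C should cleave both methyl ethers by chelation to the neighbouring quinone carbonyls, since each methoxy group sits peri to a carbonyl. Aqueous work-up would give 25 directly; this fallback makes no new compound (F0).

3. Step 8. The basic amido catalyst may move the skipped alkene of 16 into conjugation with the ynone, or facial discrimination between the alkynyl and the allylic substituent may be poor. The fallback sets out from 16 and replaces catalytic transfer hydrogenation by a stoichiometric, base-free Midland reduction with (S)-Alpine-Borane (B-isopinocampheyl-9-borabicyclo[3.3.1]nonane from (−)-α-pinene), neat at rt. Hydride is delivered from the pinanyl group in a six-membered boat transition state with the slim alkyne as the small substituent, which should again give the (S)-alcohol. It returns to the route at 17 and makes no new compound (F0).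

**Further compounds**

F1 | step 11 | lithium (S)-3-(tert-butyldimethylsilyloxy)-6-methylhept-5-en-1-yn-1-ide | CC(C)=CC[C@H](O[Si](C)(C)C(C)(C)C)C#C[Li]
F2 | step 11 | 8-[(3S)-3-(tert-butyldimethylsilyloxy)-6-methylhept-5-en-1-yn-1-yl]-8-hydroxy-2,5-dimethoxybicyclo[4.2.0]octa-1,3,5-trien-7-one (epimers at C8) | CC(C)=CC[C@H](O[Si](C)(C)C(C)(C)C)C#CC1(O)C(=O)c2c(OC)ccc(OC)c21
F0 | step 14 | none | none
F0 | step 8 | none | none
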